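**Retrosynthetic overview**

1. The strategy rests on the cyclohexane of the elemane half: quaternary C10' (methyl, vinyl) sits next to C5' (isopropenyl) in a trans-1,2-dialkenylcyclohexane, which a thermal [3,3] shift traces back to the (E,E)-cyclodeca-1,5-diene 23 (C5'–C10' opened, C2'–C3' closed).
2. The ten-membered ring of 23 is opened at C2'–C3' to an allylic sulfone carbanion and an allylic bromide (21); the sulfone is removed after ring closure.
3. The spiro dihydropyran (O–C11 and C13–C13' bonds) comes from a hetero-Diels–Alder reaction of the acyclic 2-substituted acrolein 17 with alantolactone 18, run before the ten-membered ring exists so that heating cannot trigger the rearrangement early.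
4. Chain 17 comes from (S)-limonene: C10 hydroxylation, ozonolytic ring cleavage, Wittig reaction at the aldehyde (C4'=C5') and Horner–Wadsworth–Emmons reaction at the ketone (C1'=C10'); C7' is limonene C4.
5. Ring order: eudesmanolide rings bought with 18, then the dihydropyran (step 11), the ten-membered ring (step 14), and last the cyclohexane by ring contraction (step 16).

Key step: step 16

Numbering: the eudesmanolide half has plain biogenetic locants (lactone C12, spiro C11, former methylene C13); the germacrane/elemane half has primed locants.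

Assumption: tert-butyl 2-(triphenylphosphoranylidene)propanoate (8) is taken as a purchased reagent; its tert-butyl ester is what lets the two enoates of 11 be reduced one after the other.

**Route**

Step 1
Reactants: 1 (S)-(−)-limonene
Product: 4 (S)-p-mentha-1,8-dien-10-ol, via allyllithium 2 (not isolated), via dimethyl allylboronate 3 (not isolated)
Conditions: n-BuLi, TMEDA, hexane, 20 °C, 24 h; B(OMe)3, THF, −78 °C; H2O2, aq. NaOH, 0 °C
Reagents that add atoms: hydrogen peroxide, OO
Why: TMEDA-activated n-BuLi is known to deprotonate limonene at the isopropenyl methyl to a symmetric 2-substituted allyllithium, and borylation then oxidation (allylmetal hydroxylation) should give the allylic alcohol without touching the C4 stereocentre.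

Step 2
Reactants: 4 (S)-p-mentha-1,8-dien-10-ol
Product: 5 (S)-10-(tert-butyldimethylsilyloxy)-p-mentha-1,8-diene
Conditions: t-BuMe2SiCl, imidazole, DMF, 20 °C
Reagents that add atoms: tert-butyldimethylsilyl chloride, CC(C)(C)[Si](C)(C)Cl
Why: Standard silylation of a primary alcohol; the ether masks the future C12' aldehyde through the olefination and hydride steps.

Step 3
Reactants: 5 (S)-10-(tert-butyldimethylsilyloxy)-p-mentha-1,8-diene
Product: 7 (3S)-3-[3-(tert-butyldimethylsilyloxy)prop-1-en-2-yl]-6-oxoheptanal, via secondary ozonide 6 (not isolated)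
Conditions: O3 (1 equiv), CH2Cl2, −78 °C, Sudan Red 7B end point; PPh3, −78 to 20 °C
Reagents that add atoms: ozone, [O-][O+]=O
Why: Ozonolysis with reductive work-up; ozone should attack the electron-rich trisubstituted ring alkene much faster than the 1,1-disubstituted alkene deactivated by its allylic silyloxy group, and the indicator dye limits over-oxidation.

Step 4
Reactants: 7 (3S)-3-[3-(tert-butyldimethylsilyloxy)prop-1-en-2-yl]-6-oxoheptanal; 8 tert-butyl 2-(triphenylphosphoranylidene)propanoate
Product: 9 tert-butyl (2E,5S)-5-[3-(tert-butyldimethylsilyloxy)prop-1-en-2-yl]-2-methyl-8-oxonon-2-enoate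
Conditions: CH2Cl2, 20 to 40 °C, 16 h
Reagents that add atoms: none
Why: Wittig reaction; the ester-stabilised ylide reacts with the aldehyde and not with the methyl ketone and should give the E trisubstituted enoate (C4'=C5').

Step 5
Reactants: 9 tert-butyl (2E,5S)-5-[3-(tert-butyldimethylsilyloxy)prop-1-en-2-yl]-2-methyl-8-oxonon-2-enoate; 10 triethyl phosphonoacetate
Product: 11 1-tert-butyl 10-ethyl (2E,5S,8E)-5-[3-(tert-butyldimethylsilyloxy)prop-1-en-2-yl]-2,8-dimethyldeca-2,8-dienedioate
Conditions: NaH, THF, 0 to 20 °C; chromatographic removal of the minor 8Z isomer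
Reagents that add atoms: none
Why: Horner–Wadsworth–Emmons olefination of the methyl ketone should give mainly the E β,β-disubstituted enoate (C1'=C10'), and the two geometric isomers of such enoates are normally separable on silica.

Step 6
Reactants: 11 1-tert-butyl 10-ethyl (2E,5S,8E)-5-[3-(tert-butyldimethylsilyloxy)prop-1-en-2-yl]-2,8-dimethyldeca-2,8-dienedioate
Product: 12 tert-butyl (2E,5S,8E)-5-[3-(tert-butyldimethylsilyloxy)prop-1-en-2-yl]-10-hydroxy-2,8-dimethyldeca-2,8-dienoate
Conditions: i-Bu2AlH (2.2 equiv), CH2Cl2, −78 °C; aq. potassium sodium tartrate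
Reagents that add atoms: none
Why: Ester reduction by i-Bu2AlH at −78 °C; the ethyl ester should go to the allylic alcohol while the tert-butyl ester, shielded by the tert-butyl group and the α-methyl branch, is expected to survive.

Step 7
Reactants: 12 tert-butyl (2E,5S,8E)-5-[3-(tert-butyldimethylsilyloxy)prop-1-en-2-yl]-10-hydroxy-2,8-dimethyldeca-2,8-dienoate
Product: 14 tert-butyl (2E,5S,8E)-5-[3-(tert-butyldimethylsilyloxy)prop-1-en-2-yl]-2,8-dimethyl-10-(phenylsulfonyl)deca-2,8-dienoate, via allylic bromide 13 (not isolated)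
Conditions: CBr4, PPh3, CH2Cl2, 0 °C; PhSO2Na, DMF, 20 °C
Reagents that add atoms: sodium benzenesulfinate, [Na+].[O-]S(=O)c1ccccc1
Why: Appel bromination of the primary allylic alcohol followed by SN2 S-alkylation of benzenesulfinate should give the geranyl-type sulfone at C2' with the E alkene retained.

Step 8
Reactants: 14 tert-butyl (2E,5S,8E)-5-[3-(tert-butyldimethylsilyloxy)prop-1-en-2-yl]-2,8-dimethyl-10-(phenylsulfonyl)deca-2,8-dienoate
Product: 15 (2E,5S,8E)-5-[3-(tert-butyldimethylsilyloxy)prop-1-en-2-yl]-2,8-dimethyl-10-(phenylsulfonyl)deca-2,8-dien-1-ol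
Conditions: i-Bu2AlH (4 equiv), CH2Cl2, −78 to 0 °C; aq. potassium sodium tartrate
Reagents that add atoms: none
Why: Excess i-Bu2AlH at higher temperature performs the 1,2-reduction of the hindered tert-butyl enoate; sulfone and silyl ether are inert to it.

Step 9
Reactants: 15 (2E,5S,8E)-5-[3-(tert-butyldimethylsilyloxy)prop-1-en-2-yl]-2,8-dimethyl-10-(phenylsulfonyl)deca-2,8-dien-1-ol
Product: 16 (2E,5S,8E)-5-(3-hydroxyprop-1-en-2-yl)-2,8-dimethyl-10-(phenylsulfonyl)deca-2,8-dien-1-ol
Conditions: Bu4NF, THF, 0 to 20 °C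
Reagents that add atoms: none
Why: Fluoride-induced cleavage of the silyl ether; the allylic sulfone is not affected by the weakly basic fluoride.

Step 10
Reactants: 16 (2E,5S,8E)-5-(3-hydroxyprop-1-en-2-yl)-2,8-dimethyl-10-(phenylsulfonyl)deca-2,8-dien-1-ol
Product: 17 (2E,5S,8E)-2,8-dimethyl-5-(3-oxoprop-1-en-2-yl)-10-(phenylsulfonyl)deca-2,8-dienal
Conditions: MnO2 (excess), CH2Cl2, 20 °C; used at once
Reagents that add atoms: none
Why: MnO2 oxidises both primary allylic alcohols to enals without over-oxidation; only the C12' enal is a 2-substituted, β-unsubstituted acrolein able to act as a fast heterodiene.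

Step 11
Reactants: 17 (2E,5S,8E)-2,8-dimethyl-5-(3-oxoprop-1-en-2-yl)-10-(phenylsulfonyl)deca-2,8-dienal; 18 alantolactone
Product: 19 (11R)-spiro dihydropyran adduct of alantolactone carrying at pyran C5 the (2E,5S,8E)-2,8-dimethyl-1-oxo-10-(phenylsulfonyl)deca-2,8-dien-5-yl chain
Conditions: 18 (3 equiv, excess recovered), BHT, toluene (2 M), sealed tube, 110 °C, 24–48 h
Reagents that add atoms: none
Why: Thermal hetero-Diels–Alder reaction with the regiochemistry of acrolein-type dimerisation (O to C11, C13' to C13); the β-unsubstituted 2-alkylacrolein should react far faster than the β-substituted C3' enal, and attack on the exocyclic alkene from the convex H7/H8 face of the cis-fused lactone sets the spiro centre C11 (R).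

Step 12
Reactants: 19 spiro dihydropyran adduct with C3' enal
Product: 20 spiro dihydropyran adduct with C3' allylic alcohol
Conditions: NaBH4, CeCl3·7H2O, MeOH/THF, −40 °C
Reagents that add atoms: none
Why: Luche reduction gives clean 1,2-reduction of the enal; the hindered lactone, the enol ether and the sulfone are not reduced by borohydride at this temperature.

Step 13
Reactants: 20 spiro dihydropyran adduct with C3' allylic alcohol
Product: 21 spiro dihydropyran adduct with C3' allylic bromide
Conditions: CBr4, PPh3, 2,6-lutidine, CH2Cl2, −20 °C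
Reagents that add atoms: carbon tetrabromide, BrC(Br)(Br)Br
Why: Appel bromination under buffered, near-neutral conditions turns the primary allylic alcohol into the bromide without acid that would hydrate the enol ether.

Step 14
Reactants: 21 spiro dihydropyran adduct with C3' allylic bromide
Product: 22 2'-(phenylsulfonyl)-(1'(10')E,4'E)-cyclodecadiene (C2' epimers)
Conditions: LiN(SiMe3)2, THF, −78 to 0 °C, syringe-pump addition to 2 mM
Reagents that add atoms: none
Why: Intramolecular alkylation of the α-sulfonyl allyl carbanion at its α-carbon by the primary allylic bromide under high dilution is the established way to close (E,E)-cyclodeca-1,5-dienes; both alkene geometries are retained, the lactone has no α-hydrogen, and the new sulfonyl-bearing C2' forms as an epimer mixture that does not matter.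

Step 15
Reactants: 22 2'-(phenylsulfonyl)-(1'(10')E,4'E)-cyclodecadiene
Product: 23 (1'(10')E,4'E,7'S)-cyclodeca-1,5-diene isomer of the target
Conditions: 6% Na(Hg), Na2HPO4, MeOH/THF, −20 °C
Reagents that add atoms: none
Why: Buffered sodium amalgam reductive desulfonylation; electron transfer expels benzenesulfinate and the allyl anion should be protonated at the less substituted C2', keeping the trisubstituted E alkene, while the low temperature keeps the 1,5-diene from rearranging.

Step 16
Reactants: 23 (1'(10')E,4'E,7'S)-cyclodeca-1,5-diene isomer of the target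
Product: 24 CNP0175206.1
Conditions: toluene (degassed, 0.02 M), BHT, trace K2CO3, base-washed sealed tube, 150 °C, 2 h
Reagents that add atoms: none
Why: Heating drives a concerted suprafacial [3,3]-sigmatropic (Cope) shift of the C10'=C1'–C2'–C3'–C4'=C5' unit, in which C2'–C3' breaks while C5'–C10' forms, and the equilibrium lies on the side of the strain-free divinylcyclohexane. The closest known reaction is the thermal rearrangement of germacrene A to β-elemene. The cyclohexane closes by transannular C–C bond formation inside the ten-membered ring through a chair-like six-centre transition state that needs the crossed conformer of the two E alkenes. C10' and C5' are set together: the two E double bonds and the chair array force vinyl (C10') and isopropenyl (C5') trans, and the existing C7' centre, whose large pyranyl group stays pseudo-equatorial, decides which crossed conformer reacts and so fixes both new centres relative to C7'. The step needs diastereoselectivity (chair over boat, equatorial over axial C7' substituent); the lactone has no α-hydrogen and the enol ether is protected by neutral, acid-free conditions.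

**Compound list**

1 | (S)-(−)-limonene | CC1=CC[C@H](CC1)C(=C)C | starting material
2 | 10-lithio-(S)-limonene (allyllithium, not isolated) | CC1=CC[C@H](CC1)C(=C)C[Li] | intermediate
3 | dimethyl [2-((1S)-4-methylcyclohex-3-en-1-yl)prop-2-en-1-yl]boronate (not isolated) | CC1=CC[C@H](CC1)C(=C)CB(OC)OC | intermediate
4 | (S)-p-mentha-1,8-dien-10-ol | CC1=CC[C@H](CC1)C(=C)CO | intermediate
5 | (S)-10-(tert-butyldimethylsilyloxy)-p-mentha-1,8-diene | CC1=CC[C@H](CC1)C(=C)CO[Si](C)(C)C(C)(C)C | intermediate
6 | secondary ozonide (1,2,4-trioxolane) of the ring alkene of 5 (not isolated, acetal carbons unassigned) | CC12OOC(C[C@H](CC1)C(=C)CO[Si](C)(C)C(C)(C)C)O2 | intermediate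
7 | (3S)-3-[3-(tert-butyldimethylsilyloxy)prop-1-en-2-yl]-6-oxoheptanal | O=CC[C@H](CCC(C)=O)C(=C)CO[Si](C)(C)C(C)(C)C | intermediate
8 | tert-butyl 2-(triphenylphosphoranylidene)propanoate | CC(C(=O)OC(C)(C)C)=P(c1ccccc1)(c1ccccc1)c1ccccc1 | starting material
9 | tert-butyl (2E,5S)-5-[3-(tert-butyldimethylsilyloxy)prop-1-en-2-yl]-2-methyl-8-oxonon-2-enoate | CC(C)(C)OC(=O)/C(C)=C/C[C@H](CCC(C)=O)C(=C)CO[Si](C)(C)C(C)(C)C | intermediate
10 | triethyl phosphonoacetate | CCOC(=O)CP(=O)(OCC)OCC | starting material
11 | 1-tert-butyl 10-ethyl (2E,5S,8E)-5-[3-(tert-butyldimethylsilyloxy)prop-1-en-2-yl]-2,8-dimethyldeca-2,8-dienedioate | CC(C)(C)OC(=O)/C(C)=C/C[C@H](CC/C(C)=C/C(=O)OCC)C(=C)CO[Si](C)(C)C(C)(C)C | intermediate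
12 | tert-butyl (2E,5S,8E)-5-[3-(tert-butyldimethylsilyloxy)prop-1-en-2-yl]-10-hydroxy-2,8-dimethyldeca-2,8-dienoate | CC(C)(C)OC(=O)/C(C)=C/C[C@H](CC/C(C)=C/CO)C(=C)CO[Si](C)(C)C(C)(C)C | intermediate
13 | tert-butyl (2E,5S,8E)-10-bromo-5-[3-(tert-butyldimethylsilyloxy)prop-1-en-2-yl]-2,8-dimethyldeca-2,8-dienoate (not isolated) | CC(C)(C)OC(=O)/C(C)=C/C[C@H](CC/C(C)=C/CBr)C(=C)CO[Si](C)(C)C(C)(C)C | intermediate
14 | tert-butyl (2E,5S,8E)-5-[3-(tert-butyldimethylsilyloxy)prop-1-en-2-yl]-2,8-dimethyl-10-(phenylsulfonyl)deca-2,8-dienoate | CC(C)(C)OC(=O)/C(C)=C/C[C@H](CC/C(C)=C/CS(=O)(=O)c1ccccc1)C(=C)CO[Si](C)(C)C(C)(C)C | intermediate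
15 | (2E,5S,8E)-5-[3-(tert-butyldimethylsilyloxy)prop-1-en-2-yl]-2,8-dimethyl-10-(phenylsulfonyl)deca-2,8-dien-1-ol | OC/C(C)=C/C[C@H](CC/C(C)=C/CS(=O)(=O)c1ccccc1)C(=C)CO[Si](C)(C)C(C)(C)C | intermediate
16 | (2E,5S,8E)-5-(3-hydroxyprop-1-en-2-yl)-2,8-dimethyl-10-(phenylsulfonyl)deca-2,8-dien-1-ol | OC/C(C)=C/C[C@H](CC/C(C)=C/CS(=O)(=O)c1ccccc1)C(=C)CO | intermediate
17 | (2E,5S,8E)-2,8-dimethyl-5-(3-oxoprop-1-en-2-yl)-10-(phenylsulfonyl)deca-2,8-dienal | O=C/C(C)=C/C[C@H](CC/C(C)=C/CS(=O)(=O)c1ccccc1)C(=C)C=O | intermediate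
18 | alantolactone | C=C1C(=O)O[C@@H]2C[C@@]3(C)CCC[C@H](C)C3=C[C@@H]21 | starting material
19 | (11R)-spiro[alantolactone C11, 3,4-dihydro-2H-pyran C2] adduct with the (2E,5S,8E)-2,8-dimethyl-1-oxo-10-(phenylsulfonyl)deca-2,8-dien-5-yl chain on pyran C5 | O=C/C(C)=C/C[C@H](CC/C(C)=C/CS(=O)(=O)c1ccccc1)C1=CO[C@@]2(CC1)C(=O)O[C@@H]1C[C@@]3(C)CCC[C@H](C)C3=C[C@@H]12 | intermediate
20 | C3' allylic alcohol of 19 (1-hydroxy chain terminus) | OC/C(C)=C/C[C@H](CC/C(C)=C/CS(=O)(=O)c1ccccc1)C1=CO[C@@]2(CC1)C(=O)O[C@@H]1C[C@@]3(C)CCC[C@H](C)C3=C[C@@H]12 | intermediate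
21 | C3' allylic bromide of 20 | BrC/C(C)=C/C[C@H](CC/C(C)=C/CS(=O)(=O)c1ccccc1)C1=CO[C@@]2(CC1)C(=O)O[C@@H]1C[C@@]3(C)CCC[C@H](C)C3=C[C@@H]12 | intermediate
22 | 2'-(phenylsulfonyl) derivative of 23 (C2' epimers) | C/C1=C\C[C@@H](C2=CO[C@@]3(CC2)C(=O)O[C@@H]2C[C@@]4(C)CCC[C@H](C)C4=C[C@@H]23)CC/C(C)=C/C(S(=O)(=O)c2ccccc2)C1 | intermediate
23 | (E,E)-cyclodeca-1,5-diene isomer of the target: pyran C5 bears the (1S,3E,7E)-4,8-dimethylcyclodeca-3,7-dien-1-yl ring | C/C1=C\C[C@@H](C2=CO[C@@]3(CC2)C(=O)O[C@@H]2C[C@@]4(C)CCC[C@H](C)C4=C[C@@H]23)CC/C(C)=C/CC1 | intermediate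
24 | CNP0175206.1 | C=C[C@@]1(C)CC[C@H](C2=CO[C@@]3(CC2)C(=O)O[C@@H]2C[C@@]4(C)CCC[C@H](C)C4=C[C@@H]23)C[C@@H]1C(=C)C | target

**Step count and risks**

Total step count: 16. Longest linear sequence: 16 steps (1 to 24); 8, 10 and 18 are bought.

Steps most likely to fail:

Step 11 (hetero-Diels–Alder). The bimolecular cycloaddition may be outrun by self-condensation or polymerisation of the doubly unsaturated dialdehyde, or the second (C3') enal may take part, and facial selectivity at C11 may be incomplete. Fallback: leave only one heterodiene in the molecule. Setting out from 15, t-BuPh2SiCl and imidazole should give the mixed bis-silyl ether F1. Catalytic camphorsulfonic acid in MeOH/CH2Cl2 at 0 °C should remove only the tert-butyldimethylsilyl group to give the C12' alcohol F2. MnO2 should then give the mono-enal F3, which can be heated with 18 more forcingly (neat, 120–130 °C) to the silyl-protected adduct F4. Bu4NF buffered with AcOH frees the C3' alcohol and the route is rejoined at 20.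

Step 14 (ten-membered ring closure). Intermolecular alkylation (oligomerisation), elimination of HBr, or interference of the bulky lactone half with the folded conformer may win over ring closure. Fallback: close the ring before the lactone half is attached. Setting out from 15, CBr4/PPh3 should give the allylic bromide F5, and LiN(SiMe3)2 under high dilution (with a polar additive if needed, as no lactone is present) the cyclic sulfone F6. Without a lactone the sulfone can be removed by the regio-reliable hydride method, catalytic Pd(dppp)Cl2 with LiBHEt3 at 0 °C, to give the germacratriene silyl ether F7. Bu4NF gives the trienol F8 and MnO2 the trienal F9. The cycloaddition with 18 is then run under 1.2 GPa in CH2Cl2 at 20 °C, below the temperature of the rearrangement, and the route is rejoined at 23.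

Step 15 (desulfonylation). The allyl anion formed on electron transfer may be protonated at C10' or lose its E geometry, and methoxide formed in the reduction may open the lactone. Fallback: rearrange first, so that the sulfone is no longer allylic. Setting out from 22, heating as in step 16 should move the sulfonyl group onto the new vinyl terminus and give the vinyl sulfone F10 (mixture of geometric isomers, which does not matter). Reductive desulfonylation of this vinyl sulfone with Na2S2O4 and NaHCO3 in aqueous DMF, which passes through no allyl anion, should give the terminal vinyl group, and the route is rejoined at 24.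

**Further compounds**

F1 | step 11 | (2E,5S,8E)-1-(tert-butyldiphenylsilyloxy)-5-[3-(tert-butyldimethylsilyloxy)prop-1-en-2-yl]-2,8-dimethyl-10-(phenylsulfonyl)deca-2,8-diene | CC(C)(C)[Si](OC/C(C)=C/C[C@H](CC/C(C)=C/CS(=O)(=O)c1ccccc1)C(=C)CO[Si](C)(C)C(C)(C)C)(c1ccccc1)c1ccccc1
F2 | step 11 | 2-[(2E,5S,8E)-1-(tert-butyldiphenylsilyloxy)-2,8-dimethyl-10-(phenylsulfonyl)deca-2,8-dien-5-yl]prop-2-en-1-ol | CC(C)(C)[Si](OC/C(C)=C/C[C@H](CC/C(C)=C/CS(=O)(=O)c1ccccc1)C(=C)CO)(c1ccccc1)c1ccccc1
F3 | step 11 | 2-[(2E,5S,8E)-1-(tert-butyldiphenylsilyloxy)-2,8-dimethyl-10-(phenylsulfonyl)deca-2,8-dien-5-yl]prop-2-enal | CC(C)(C)[Si](OC/C(C)=C/C[C@H](CC/C(C)=C/CS(=O)(=O)c1ccccc1)C(=C)C=O)(c1ccccc1)c1ccccc1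
F4 | step 11 | tert-butyldiphenylsilyl ether of 20 | CC(C)(C)[Si](OC/C(C)=C/C[C@H](CC/C(C)=C/CS(=O)(=O)c1ccccc1)C1=CO[C@@]2(CC1)C(=O)O[C@@H]1C[C@@]3(C)CCC[C@H](C)C3=C[C@@H]12)(c1ccccc1)c1ccccc1
F5 | step 14 | (2E,5S,8E)-1-bromo-5-[3-(tert-butyldimethylsilyloxy)prop-1-en-2-yl]-2,8-dimethyl-10-(phenylsulfonyl)deca-2,8-diene | BrC/C(C)=C/C[C@H](CC/C(C)=C/CS(=O)(=O)c1ccccc1)C(=C)CO[Si](C)(C)C(C)(C)C
F6 | step 14 | (1(10)E,4E,7S)-12-(tert-butyldimethylsilyloxy)-2-(phenylsulfonyl)germacra-1(10),4,11(13)-triene (C2 epimers) | C/C1=C\C[C@@H](C(=C)CO[Si](C)(C)C(C)(C)C)CC/C(C)=C/C(S(=O)(=O)c2ccccc2)C1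
F7 | step 14 | (1(10)E,4E,7S)-12-(tert-butyldimethylsilyloxy)germacra-1(10),4,11(13)-triene | C/C1=C\C[C@@H](C(=C)CO[Si](C)(C)C(C)(C)C)CC/C(C)=C/CC1
F8 | step 14 | (1(10)E,4E,7S)-germacra-1(10),4,11(13)-trien-12-ol | C/C1=C\C[C@@H](C(=C)CO)CC/C(C)=C/CC1
F9 | step 14 | (1(10)E,4E,7S)-germacra-1(10),4,11(13)-trien-12-al | C/C1=C\C[C@@H](C(=C)C=O)CC/C(C)=C/CC1
F10 | step 15 | 2'-(phenylsulfonyl) derivative of 24 (vinyl sulfone, geometric isomers) | O=S(=O)(C=C[C@@]1(C)CC[C@H](C2=CO[C@@]3(CC2)C(=O)O[C@@H]2C[C@@]4(C)CCC[C@H](C)C4=C[C@@H]23)C[C@@H]1C(=C)C)c1ccccc1
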